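A small charge of free catalyst, 50 µM in red and 60 µM in ochre against 10 mM of starting material, has to turn over many times, so when you asked for a quick number I fitted no mechanism.

| flask | starting material | reagent | free catalyst | remark | time |
|---|---|---|---|---|---|
| west | 10 mM | 10 mM | 59 µM | run made earlier |  |
| north-east | 10 mM | 10 mM | 91 µM | run made earlier |  |
| red | 10 mM | 10.0 mM | 50 µM |  | 2.5 h |
| ochre | 10 mM | 10.0 mM | 60 µM |  | 2.5 h |

| run | time / min | starting material / % | catalyst intermediate C / % | catalyst intermediate B / % | target / % |
|---|---|---|---|---|---|
| west | 8.00 | 97.5 | 0 | 0 | 2.4 |
| west | 15.0 | 96.5 | 0 | 0 | 3.8 |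
| west | 30.0 | 91.7 | 0.1 | 0 | 7.3 |
| west | 60.0 | 84.8 | 0.2 | 0 | 15.3 |
| west | 120 | 71.0 | 0.4 | 0 | 28.7 |
| north-east | 8.00 | 96.4 | 0.1 | 0 | 2.8 |
| north-east | 15.0 | 93.6 | 0.2 | 0.4 | 5.3 |
| north-east | 30.0 | 88.0 | 0.4 | 0.3 | 11.8 |
| north-east | 60.0 | 76.4 | 0 | 0.3 | 22.7 |
| north-east | 120 | 57.9 | 0.3 | 0 | 42.0 |

(readings scatter by 0.3 percentage points)

- which of these there is most of at the end, counted by the starting material in it, red (catalyst intermediate C / catalyst intermediate B / target / starting material)
- which of these there is most of at the end, counted by the starting material in it, ochre (catalyst intermediate C / catalyst intermediate B / target / starting material)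
- final amount of the leader among these, as a percentage of the starting material charged, in red
- final amount of the leader among these, as a percentage of the starting material charged, in ochre

All four flasks had the same charges of starting material and reagent. With those held, and the catalyst coming back at each turn, I assumed that the starting material left in a flask depended on time and [free catalyst] charged through their product, so I read each flask in minutes of west:

red: 127 min
ochre: 153 min
north-east at its last reading: 185 min

This catalyst clock, time multiplied by [free catalyst] charged and divided by the same charge in west, is what kineticists call time normalisation. I tested it first: north-east at 30.0 min stood at 46.3 min, where west's neighbouring readings gave 88.0 % and north-east read 88.0 %. A straight line from west's last reading, 71.0 %, to north-east's, 57.9 %, then gave me starting material of: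

red: 69.6 %
ochre: 64.4 %

Your forecast named starting material as leader in both flasks, at 69.2 % in red and 64.4 % in ochre, on this ground: “The rate is therefore first order in catalyst.” Its numbers lay close to mine but came from its own exponential, not from my line.

The flasks gave starting material as leader in red at 69.4 % and starting material in ochre at 64.1 %.

    reagent + free catalyst → catalyst intermediate A (k = 6100 L mol⁻¹ h⁻¹)
    starting material + catalyst intermediate A ⇌ catalyst intermediate B (K = 500 L mol⁻¹, k = 8.20 × 10⁵ L mol⁻¹ h⁻¹)
    catalyst intermediate B → catalyst intermediate C (k = 130 h⁻¹)
    catalyst intermediate C → free catalyst + target (k = 85.0 h⁻¹)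

In ochre at 1.17 h, free catalyst had a half-life of 0.83 min by its step with reagent, while reagent had 3.9 h by that same step. Ochre, at 153 min on the clock, ended with 53.7 % of its catalyst free, 5.44 % as intermediate A, 16.1 % as intermediate B and 24.7 % as intermediate C, and those last two held 0.0969 % and 0.148 % of the starting material.

A further flask, like ochre but with 0.036 mM of free catalyst, stood at 91.5 min on the clock, beside north-east at 60.0 min, which stood at 92.5 min and read 76.4 %. The computed flask ended with 77.4 % of its starting material left.

The numbers in the tables are calculated from invented constants, and the scatter is random.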